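**Retrosynthetic overview**

1. The 12-membered dilactone is cut at both ester C–O bonds. Each is made by Mitsunobu displacement with inversion at C2, the ring-closing one last.
2. Each carboxyl carbon comes from an aryl iodide: CO2 on the aryllithium for ring A, CO and water with palladium for ring B. The fourth oxygen of ring B is put in at the same iodide position, followed by re-iodination.
3. Key C–C bond: C1–C2 of the side chain, from the aryl aldehyde carbon and an acetyl anion equivalent (1-ethoxyvinyllithium). It is run once and racemic, because the two side chains are mirror images.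
4. Stereochemistry: chelation-controlled reduction (anti), then one lipase resolution sends the (1S,2R) enantiomer to ring A and the (1R,2S) enantiomer to ring B.
5. Rings: both benzene rings come from methyl 3,5-dihydroxy-4-methoxybenzoate; the only ring formed is the macrocycle (step 13).

Assumption: read from the SMILES, the side chain on ring A (the ring with one aromatic H) is (1S,2S) and that on ring B is (1R,2R), C1 being the benzylic carbon; Bn = benzyl, BOM = benzyloxymethyl, TBS = tert-butyldimethylsilyl.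

**Route**

Step 1
Reactants: 1 methyl 3,5-dihydroxy-4-methoxybenzoate
Product: 2 methyl 3,5-bis(benzyloxy)-4-methoxybenzoate
Conditions: BnBr, K2CO3, DMF, 60 °C
Reagents that add atoms: benzyl bromide, BrCc1ccccc1
Why: Williamson ether synthesis on both phenols; benzyl is chosen because it is removed by hydrogenolysis in the last step.

Step 2
Reactants: 2 methyl 3,5-bis(benzyloxy)-4-methoxybenzoate
Product: 3 3,5-bis(benzyloxy)-4-methoxybenzaldehyde
Conditions: DIBAL-H (1.1 equiv), toluene, −78 °C; MeOH quench at −78 °C, Rochelle salt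
Reagents that add atoms: none
Why: Partial reduction of an ester with DIBAL-H, where the tetrahedral aluminium hemiacetal survives until the cold quench and then gives the aldehyde.

Step 3
Reactants: 3 3,5-bis(benzyloxy)-4-methoxybenzaldehyde
Product: 4 3,5-bis(benzyloxy)-2-iodo-4-methoxybenzaldehyde
Conditions: N-iodosuccinimide (1.05 equiv), CF3CO2H (cat.), MeCN, 0 °C to rt
Reagents that add atoms: N-iodosuccinimide, O=C1CCC(=O)N1I
Why: Electrophilic aromatic iodination at one of the two equivalent free positions (ortho to one benzyloxy group, para to the other); the iodide is the later handle for both carboxyl groups and for the extra phenol of ring B.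

Step 4
Reactants: 4 3,5-bis(benzyloxy)-2-iodo-4-methoxybenzaldehyde; 5 ethyl vinyl ether
Product: 9 racemic 1-[3,5-bis(benzyloxy)-2-iodo-4-methoxyphenyl]-1-(benzyloxymethoxy)propan-2-one, via 1-ethoxyvinyllithium 6 (not isolated), via lithium alkoxide adduct 7 (not isolated), via BOM-protected enol ether 8 (not isolated)
Conditions: 5 (3 equiv), t-BuLi (1.3 equiv), THF, −78 to 0 °C; then 4, −78 °C; then BnOCH2Cl, DMPU, −78 °C to rt; then 1 M HCl, THF, 0 °C
Reagents that add atoms: benzyl chloromethyl ether, ClCOCc1ccccc1; water, O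
Why: Key step, acyl anion addition (1-ethoxyvinyllithium as an acetyl anion equivalent): the masked acetyl carbon attacks the aldehyde carbon so that two carbonyl carbons are joined, the alkoxide is capped in the same flask as the chelating, hydrogenolysable BOM ether and mild acid unmasks the ketone; the benzylic stereocentre is made racemic on purpose because ring A needs 1S and ring B needs 1R, so one coupling feeds both halves.

Step 5
Reactants: 9 racemic 1-[3,5-bis(benzyloxy)-2-iodo-4-methoxyphenyl]-1-(benzyloxymethoxy)propan-2-one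
Product: 10 racemic anti alcohol (1S*,2R*)-1-[3,5-bis(benzyloxy)-2-iodo-4-methoxyphenyl]-1-(benzyloxymethoxy)propan-2-ol
Conditions: Zn(BH4)2, Et2O, −20 °C
Reagents that add atoms: none
Why: Chelation-controlled (Cram chelate) hydride reduction: zinc bridges the ketone and the BOM oxygen and hydride enters past the small hydrogen, which sets C2 anti to C1 (expected d.r. at least 10:1, minor syn isomer removed on silica).

Step 6
Reactants: 10 racemic anti alcohol (1S*,2R*)-1-[3,5-bis(benzyloxy)-2-iodo-4-methoxyphenyl]-1-(benzyloxymethoxy)propan-2-ol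
Product: 11 (1S,2R)-1-[3,5-bis(benzyloxy)-2-iodo-4-methoxyphenyl]-1-(benzyloxymethoxy)propan-2-yl acetate; 12 (1R,2S)-1-[3,5-bis(benzyloxy)-2-iodo-4-methoxyphenyl]-1-(benzyloxymethoxy)propan-2-ol (unreacted enantiomer, isolated as well)
Conditions: Novozym 435 (immobilised Candida antarctica lipase B), vinyl acetate, MTBE, 40 °C, to 50% conversion
Reagents that add atoms: vinyl acetate, CC(=O)OC=C
Why: Lipase-catalysed kinetic resolution (Kazlauskas rule): the enzyme acetylates only the (2R) carbinol, so the (1S,2R) enantiomer leaves as acetate 11 for ring A and the (1R,2S) enantiomer stays as alcohol 12 for ring B, which fixes the absolute configuration of all four stereocentres and wastes neither enantiomer.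

Step 7
Reactants: 11 (1S,2R)-1-[3,5-bis(benzyloxy)-2-iodo-4-methoxyphenyl]-1-(benzyloxymethoxy)propan-2-yl acetate
Product: 14 tert-butyl{[(1S,2R)-1-[3,5-bis(benzyloxy)-2-iodo-4-methoxyphenyl]-1-(benzyloxymethoxy)propan-2-yl]oxy}dimethylsilane, via (1S,2R)-alcohol 13 (not isolated)
Conditions: K2CO3 (cat.), MeOH, rt; then TBSOTf, 2,6-lutidine, CH2Cl2, 0 °C
Reagents that add atoms: tert-butyldimethylsilyl triflate, CC(C)(C)[Si](C)(C)OS(=O)(=O)C(F)(F)F
Why: Base-catalysed transesterification frees the alcohol without touching the stereocentres and silylation masks it for the organolithium and Mitsunobu steps.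

Step 8
Reactants: 14 tert-butyl{[(1S,2R)-1-[3,5-bis(benzyloxy)-2-iodo-4-methoxyphenyl]-1-(benzyloxymethoxy)propan-2-yl]oxy}dimethylsilane
Product: 16 2,4-bis(benzyloxy)-6-[(1S,2R)-1-(benzyloxymethoxy)-2-(tert-butyldimethylsilyloxy)propyl]-3-methoxybenzoic acid, via aryllithium 15 (not isolated)
Conditions: t-BuLi (2.1 equiv), Et2O, −78 °C; CO2; then 1 M HCl to pH 3, 0 °C
Reagents that add atoms: carbon dioxide, O=C=O
Why: Iodine–lithium exchange followed by carboxylation of the aryllithium gives the hindered benzoic acid of ring A; BOM, benzyl and TBS ethers are inert at −78 °C.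

Step 9
Reactants: 12 (1R,2S)-1-[3,5-bis(benzyloxy)-2-iodo-4-methoxyphenyl]-1-(benzyloxymethoxy)propan-2-ol
Product: 20 (1R,2S)-1-(benzyloxymethoxy)-1-[2,3,5-tris(benzyloxy)-4-methoxyphenyl]propan-2-ol, via dilithio species 17 (not isolated), via arylboronate 18 (not isolated), via phenol 19 (not isolated)
Conditions: n-BuLi (1.0 equiv) then t-BuLi (2.1 equiv), THF, −78 °C; B(OMe)3, −78 °C to rt; H2O2, aq NaOH, 0 °C; then BnBr, K2CO3, DMF, rt
Reagents that add atoms: hydrogen peroxide, OO; benzyl bromide, BrCc1ccccc1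
Why: Iodine–lithium exchange on the lithium alkoxide, borylation and oxidative C–B to C–O rearrangement put the fourth oxygen of ring B where the iodine was, and the air-sensitive phenol is benzylated at once (Williamson) in preference to the secondary alcohol.

Step 10
Reactants: 20 (1R,2S)-1-(benzyloxymethoxy)-1-[2,3,5-tris(benzyloxy)-4-methoxyphenyl]propan-2-ol
Product: 21 (1R,2S)-1-(benzyloxymethoxy)-1-[2,3,5-tris(benzyloxy)-6-iodo-4-methoxyphenyl]propan-2-ol
Conditions: N-iodosuccinimide, MeCN, 0 °C to rt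
Reagents that add atoms: N-iodosuccinimide, O=C1CCC(=O)N1I
Why: Electrophilic aromatic iodination at the only ring position left, which is ortho and para to benzyloxy groups, gives the handle for the carboxyl group of ring B.

Step 11
Reactants: 16 2,4-bis(benzyloxy)-6-[(1S,2R)-1-(benzyloxymethoxy)-2-(tert-butyldimethylsilyloxy)propyl]-3-methoxybenzoic acid; 21 (1R,2S)-1-(benzyloxymethoxy)-1-[2,3,5-tris(benzyloxy)-6-iodo-4-methoxyphenyl]propan-2-ol
Product: 22 (1R,2R)-1-(benzyloxymethoxy)-1-[2,3,5-tris(benzyloxy)-6-iodo-4-methoxyphenyl]propan-2-yl 2,4-bis(benzyloxy)-6-[(1S,2R)-1-(benzyloxymethoxy)-2-(tert-butyldimethylsilyloxy)propyl]-3-methoxybenzoate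
Conditions: PPh3, DIAD, toluene, 0 °C to rt
Reagents that add atoms: none
Why: Mitsunobu esterification: the hindered acid only has to act as a carboxylate nucleophile, no acyl activation next to the benzylic BOM ether is needed, and SN2 displacement inverts C2 of the ring B fragment from S to R as the target requires.

Step 12
Reactants: 22 (1R,2R)-1-(benzyloxymethoxy)-1-[2,3,5-tris(benzyloxy)-6-iodo-4-methoxyphenyl]propan-2-yl 2,4-bis(benzyloxy)-6-[(1S,2R)-1-(benzyloxymethoxy)-2-(tert-butyldimethylsilyloxy)propyl]-3-methoxybenzoate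
Product: 23 3,4,6-tris(benzyloxy)-2-[(1R,2R)-2-({2,4-bis(benzyloxy)-6-[(1S,2R)-1-(benzyloxymethoxy)-2-(tert-butyldimethylsilyloxy)propyl]-3-methoxybenzoyl}oxy)-1-(benzyloxymethoxy)propyl]-5-methoxybenzoic acid
Conditions: Pd(OAc)2 (10 mol%), Xantphos, CO (1 atm), H2O, Et3N, 1,4-dioxane, 80 °C; citric acid work-up
Reagents that add atoms: carbon monoxide, [C-]#[O+]; water, O
Why: Palladium-catalysed hydroxycarbonylation (oxidative addition of the aryl iodide to zerovalent palladium, CO insertion, hydrolysis of the acylpalladium) installs the carboxyl group of ring B without an organolithium that would attack the ester.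

Step 13
Reactants: 23 3,4,6-tris(benzyloxy)-2-[(1R,2R)-2-({2,4-bis(benzyloxy)-6-[(1S,2R)-1-(benzyloxymethoxy)-2-(tert-butyldimethylsilyloxy)propyl]-3-methoxybenzoyl}oxy)-1-(benzyloxymethoxy)propyl]-5-methoxybenzoic acid
Product: 25 protected macrocycle (the 12-membered dilactone of the target with five O-benzyl groups on the phenols and two O-BOM groups on the benzylic oxygens; 1S,2S side chain on ring A and 1R,2R on ring B), via seco acid 24 (not isolated)
Conditions: HF·pyridine, pyridine, THF, 0 °C to rt; then PPh3, DIAD, toluene (0.002 M), slow addition, rt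
Reagents that add atoms: none
Why: Fluoride removes the TBS ether and the crude hydroxy acid is closed at once by Mitsunobu macrolactonisation under high dilution, which activates the alcohol instead of the hindered acid, never exposes the hydroxy ester to base (no collapse to the six-membered lactone) and inverts C2 of the ring A fragment from R to S.

Step 14
Reactants: 25 protected macrocycle
Product: 26 CNP0086623.3 (target)
Conditions: H2 (1 atm), Pd(OH)2/C, EtOAc–MeOH, rt, under argon on work-up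
Reagents that add atoms: none
Why: Hydrogenolysis cleaves the five benzyl ethers and the two BOM ethers (the hemiacetals lose formaldehyde) under neutral conditions that leave the base-sensitive hydroxy dilactone and its four stereocentres untouched.

**Compound list**

1 | methyl 3,5-dihydroxy-4-methoxybenzoate | COC(=O)c1cc(O)c(OC)c(O)c1 | starting material
2 | methyl 3,5-bis(benzyloxy)-4-methoxybenzoate | COC(=O)c1cc(OCc2ccccc2)c(OC)c(OCc2ccccc2)c1 | intermediate
3 | 3,5-bis(benzyloxy)-4-methoxybenzaldehyde | O=Cc1cc(OCc2ccccc2)c(OC)c(OCc2ccccc2)c1 | intermediate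
4 | 3,5-bis(benzyloxy)-2-iodo-4-methoxybenzaldehyde | O=Cc1cc(OCc2ccccc2)c(OC)c(OCc2ccccc2)c1I | intermediate
5 | ethyl vinyl ether | C=COCC | starting material
6 | 1-ethoxyvinyllithium | [Li]C(=C)OCC | intermediate
7 | lithium 1-[3,5-bis(benzyloxy)-2-iodo-4-methoxyphenyl]-2-ethoxyprop-2-en-1-olate (racemic) | [Li]OC(C(=C)OCC)c1cc(OCc2ccccc2)c(OC)c(OCc2ccccc2)c1I | intermediate
8 | 1-[3,5-bis(benzyloxy)-2-iodo-4-methoxyphenyl]-1-(benzyloxymethoxy)-2-ethoxyprop-2-ene (racemic) | C=C(OCC)C(OCOCc1ccccc1)c1cc(OCc2ccccc2)c(OC)c(OCc2ccccc2)c1I | intermediate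
9 | 1-[3,5-bis(benzyloxy)-2-iodo-4-methoxyphenyl]-1-(benzyloxymethoxy)propan-2-one (racemic) | CC(=O)C(OCOCc1ccccc1)c1cc(OCc2ccccc2)c(OC)c(OCc2ccccc2)c1I | intermediate
10 | (1S*,2R*)-1-[3,5-bis(benzyloxy)-2-iodo-4-methoxyphenyl]-1-(benzyloxymethoxy)propan-2-ol (racemate, both enantiomers written) | C[C@@H](O)[C@@H](OCOCc1ccccc1)c1cc(OCc2ccccc2)c(OC)c(OCc2ccccc2)c1I.C[C@H](O)[C@H](OCOCc1ccccc1)c1cc(OCc2ccccc2)c(OC)c(OCc2ccccc2)c1I | intermediate
11 | (1S,2R)-1-[3,5-bis(benzyloxy)-2-iodo-4-methoxyphenyl]-1-(benzyloxymethoxy)propan-2-yl acetate | C[C@@H](OC(C)=O)[C@@H](OCOCc1ccccc1)c1cc(OCc2ccccc2)c(OC)c(OCc2ccccc2)c1I | intermediate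
12 | (1R,2S)-1-[3,5-bis(benzyloxy)-2-iodo-4-methoxyphenyl]-1-(benzyloxymethoxy)propan-2-ol | C[C@H](O)[C@H](OCOCc1ccccc1)c1cc(OCc2ccccc2)c(OC)c(OCc2ccccc2)c1I | intermediate
13 | (1S,2R)-1-[3,5-bis(benzyloxy)-2-iodo-4-methoxyphenyl]-1-(benzyloxymethoxy)propan-2-ol | C[C@@H](O)[C@@H](OCOCc1ccccc1)c1cc(OCc2ccccc2)c(OC)c(OCc2ccccc2)c1I | intermediate
14 | tert-butyl{[(1S,2R)-1-[3,5-bis(benzyloxy)-2-iodo-4-methoxyphenyl]-1-(benzyloxymethoxy)propan-2-yl]oxy}dimethylsilane | C[C@@H](O[Si](C)(C)C(C)(C)C)[C@@H](OCOCc1ccccc1)c1cc(OCc2ccccc2)c(OC)c(OCc2ccccc2)c1I | intermediate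
15 | aryllithium from 14 (lithium in place of iodine) | C[C@@H](O[Si](C)(C)C(C)(C)C)[C@@H](OCOCc1ccccc1)c1cc(OCc2ccccc2)c(OC)c(OCc2ccccc2)c1[Li] | intermediate
16 | 2,4-bis(benzyloxy)-6-[(1S,2R)-1-(benzyloxymethoxy)-2-(tert-butyldimethylsilyloxy)propyl]-3-methoxybenzoic acid | C[C@@H](O[Si](C)(C)C(C)(C)C)[C@@H](OCOCc1ccccc1)c1cc(OCc2ccccc2)c(OC)c(OCc2ccccc2)c1C(=O)O | intermediate
17 | dilithio derivative of 12 (lithium alkoxide, aryllithium) | C[C@H](O[Li])[C@H](OCOCc1ccccc1)c1cc(OCc2ccccc2)c(OC)c(OCc2ccccc2)c1[Li] | intermediate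
18 | dimethyl arylboronate from 17 (lithium alkoxide) | C[C@H](O[Li])[C@H](OCOCc1ccccc1)c1cc(OCc2ccccc2)c(OC)c(OCc2ccccc2)c1B(OC)OC | intermediate
19 | 2,4-bis(benzyloxy)-6-[(1R,2S)-1-(benzyloxymethoxy)-2-hydroxypropyl]-3-methoxyphenol | C[C@H](O)[C@H](OCOCc1ccccc1)c1cc(OCc2ccccc2)c(OC)c(OCc2ccccc2)c1O | intermediate
20 | (1R,2S)-1-(benzyloxymethoxy)-1-[2,3,5-tris(benzyloxy)-4-methoxyphenyl]propan-2-ol | C[C@H](O)[C@H](OCOCc1ccccc1)c1cc(OCc2ccccc2)c(OC)c(OCc2ccccc2)c1OCc1ccccc1 | intermediate
21 | (1R,2S)-1-(benzyloxymethoxy)-1-[2,3,5-tris(benzyloxy)-6-iodo-4-methoxyphenyl]propan-2-ol | C[C@H](O)[C@H](OCOCc1ccccc1)c1c(I)c(OCc2ccccc2)c(OC)c(OCc2ccccc2)c1OCc1ccccc1 | intermediate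
22 | (1R,2R)-1-(benzyloxymethoxy)-1-[2,3,5-tris(benzyloxy)-6-iodo-4-methoxyphenyl]propan-2-yl 2,4-bis(benzyloxy)-6-[(1S,2R)-1-(benzyloxymethoxy)-2-(tert-butyldimethylsilyloxy)propyl]-3-methoxybenzoate | C[C@@H](O[Si](C)(C)C(C)(C)C)[C@@H](OCOCc1ccccc1)c1cc(OCc2ccccc2)c(OC)c(OCc2ccccc2)c1C(=O)O[C@H](C)[C@H](OCOCc1ccccc1)c1c(I)c(OCc2ccccc2)c(OC)c(OCc2ccccc2)c1OCc1ccccc1 | intermediate
23 | 3,4,6-tris(benzyloxy)-2-[(1R,2R)-2-({2,4-bis(benzyloxy)-6-[(1S,2R)-1-(benzyloxymethoxy)-2-(tert-butyldimethylsilyloxy)propyl]-3-methoxybenzoyl}oxy)-1-(benzyloxymethoxy)propyl]-5-methoxybenzoic acid | C[C@@H](O[Si](C)(C)C(C)(C)C)[C@@H](OCOCc1ccccc1)c1cc(OCc2ccccc2)c(OC)c(OCc2ccccc2)c1C(=O)O[C@H](C)[C@H](OCOCc1ccccc1)c1c(C(=O)O)c(OCc2ccccc2)c(OC)c(OCc2ccccc2)c1OCc1ccccc1 | intermediate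
24 | seco acid: 23 with a free (2R)-hydroxyl in place of the TBS ether | C[C@@H](O)[C@@H](OCOCc1ccccc1)c1cc(OCc2ccccc2)c(OC)c(OCc2ccccc2)c1C(=O)O[C@H](C)[C@H](OCOCc1ccccc1)c1c(C(=O)O)c(OCc2ccccc2)c(OC)c(OCc2ccccc2)c1OCc1ccccc1 | intermediate
25 | protected macrocycle: target dilactone with five phenolic O-benzyl and two benzylic O-BOM groups, (1S,2S) on ring A, (1R,2R) on ring B | COc1c(OCc3ccccc3)cc2c(c1OCc4ccccc4)C(=O)O[C@H](C)[C@H](OCOCc6ccccc6)c5c(OCc7ccccc7)c(OCc8ccccc8)c(OC)c(OCc9ccccc9)c5C(=O)O[C@@H](C)[C@H]2OCOCc1ccccc1 | intermediate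
26 | CNP0086623.3, 12-membered dilactone with (1S,2S) side chain on the dihydroxy-methoxy ring A and (1R,2R) side chain on the trihydroxy-methoxy ring B | COc1c(O)cc2c(c1O)C(=O)O[C@H](C)[C@H](O)c1c(O)c(O)c(OC)c(O)c1C(=O)O[C@@H](C)[C@H]2O | target

**Step count and weak points**

Total: 14 steps. Longest linear sequence: 12 steps (1–6, then 7–8 or 9–10, then 11–14).

The three steps most likely to fail:

First, step 13, the ring closure. The activated carbinol sits six atoms from the carbonyl oxygen of its own aryl ester, so ester participation or elimination can outrun the 12-membered SN2 closure. The fallback inverts the carbinol intermolecularly and closes the ring by forming the aryl–carbonyl bond instead. It sets out from 22: HF·pyridine gives the (1S,2R) hydroxy iodo ester F1; Mitsunobu reaction with formic acid (PPh3, DIAD) gives the inverted (1S,2S) formate F2; KHCO3 in MeOH at 0 °C gives the (1S,2S) hydroxy iodo ester F3; Pd(OAc)2, Xantphos, CO, Et3N in toluene at 80 °C and 0.002 M then closes the ring by carbonylative macrolactonisation with retention, returning to the route at 25.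

Second, step 11, the intermolecular Mitsunobu coupling of a 2,6-disubstituted benzoic acid with a carbinol that carries a branched neighbour. Elimination or acyloxyphosphonium side paths are possible. The fallback separates activation from displacement. It sets out from 21: MsCl and Et3N give the (1R,2S) methanesulfonate F4; acid 16 with Cs2CO3 in DMF gives the cesium carboxylate F5; heating the two at 50 °C displaces the sulfonate with inversion and returns to the route at 22.

Third, step 6, the lipase resolution. The carbinol has a very bulky neighbour and the enzyme may be too slow or too unselective. The fallback is a classical resolution through diastereomers. It sets out from 10: (S)-2-methoxy-2-phenylacetic acid, DCC and DMAP give the (S)-2-methoxy-2-phenylacetate of the (1S,2R) alcohol F6 and the (S)-2-methoxy-2-phenylacetate of the (1R,2S) alcohol F7, which are separated on silica. K2CO3 in MeOH then cleaves each ester and returns to the route at 13 (from F6, silylated as in step 7) and at 12 (from F7).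

**Further compounds**

F1 | step 13 | (1S,2R) hydroxy iodo ester (22 without the TBS group) | C[C@@H](O)[C@@H](OCOCc1ccccc1)c1cc(OCc2ccccc2)c(OC)c(OCc2ccccc2)c1C(=O)O[C@H](C)[C@H](OCOCc1ccccc1)c1c(I)c(OCc2ccccc2)c(OC)c(OCc2ccccc2)c1OCc1ccccc1
F2 | step 13 | (1S,2S) formate of F1 after inversion at C2 | C[C@H](OC=O)[C@@H](OCOCc1ccccc1)c1cc(OCc2ccccc2)c(OC)c(OCc2ccccc2)c1C(=O)O[C@H](C)[C@H](OCOCc1ccccc1)c1c(I)c(OCc2ccccc2)c(OC)c(OCc2ccccc2)c1OCc1ccccc1
F3 | step 13 | (1S,2S) hydroxy iodo ester | C[C@H](O)[C@@H](OCOCc1ccccc1)c1cc(OCc2ccccc2)c(OC)c(OCc2ccccc2)c1C(=O)O[C@H](C)[C@H](OCOCc1ccccc1)c1c(I)c(OCc2ccccc2)c(OC)c(OCc2ccccc2)c1OCc1ccccc1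
F4 | step 11 | (1R,2S)-1-(benzyloxymethoxy)-1-[2,3,5-tris(benzyloxy)-6-iodo-4-methoxyphenyl]propan-2-yl methanesulfonate | C[C@H](OS(C)(=O)=O)[C@H](OCOCc1ccccc1)c1c(I)c(OCc2ccccc2)c(OC)c(OCc2ccccc2)c1OCc1ccccc1
F5 | step 11 | cesium salt of acid 16 | C[C@@H](O[Si](C)(C)C(C)(C)C)[C@@H](OCOCc1ccccc1)c1cc(OCc2ccccc2)c(OC)c(OCc2ccccc2)c1C(=O)[O-].[Cs+]
F6 | step 6 | (S)-2-methoxy-2-phenylacetate of the (1S,2R) alcohol 13 | C[C@@H](OC(=O)[C@@H](OC)c1ccccc1)[C@@H](OCOCc1ccccc1)c1cc(OCc2ccccc2)c(OC)c(OCc2ccccc2)c1I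
F7 | step 6 | (S)-2-methoxy-2-phenylacetate of the (1R,2S) alcohol 12 | C[C@H](OC(=O)[C@@H](OC)c1ccccc1)[C@H](OCOCc1ccccc1)c1cc(OCc2ccccc2)c(OC)c(OCc2ccccc2)c1I
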